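## Structural features

The target is a 2-O-alkylglycerol. The central oxygen of glycerol carries an unbranched (CH2)8 chain whose far end is bonded to C1 of a [3]-ladderane. In the labels used here, ring D is the cyclohexane (C1–C6); it is fused through C4–C5 to cyclobutane ring A (C4, C5, C7, C8), which shares C7–C8 with ring B (C7–C10), which shares C9–C10 with terminal ring C (C9–C12). C7 is bonded to C5 and C9, C8 to C4 and C10, C11 to C9, and C12 to C10. There are seven stereocentres: the six contiguous ring-fusion methines C4, C5, C7, C8, C9 and C10 (every fusion cis, neighbouring rings anti) and C1, whose chain lies on the same face of ring D as ring A; the glycerol carbon is not stereogenic. Without the chain the core has a mirror plane through the midpoints of C1–C2, C4–C5, C7–C8, C9–C10 and C11–C12, so C1 and C2 are enantiotopic and the absolute configuration depends on which of them is alkylated and on which face. The three fused cyclobutanes are highly strained: they do not tolerate strong heating, metals that insert into strained C–C bonds, or a radical or cation on a carbon directly attached to a four-membered ring (C3, C6). The difficulty is twofold: building three linearly fused four-membered rings with all-anti topology, and placing one alkyl group enantioselectively on a ring D carbon with no neighbouring functional group. The key step uses C11 and C12, the only ladder carbons that are CH2 groups: the bond between them carries no stereochemistry, so it can be made last by contracting a five-membered sulfone (C9–C11–SO2–C12–C10) that spans them.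

## Logic of the disconnections

**C1–C1′ (ring D to chain).** From 30 the glycerol is re-protected as its benzylidene acetal (29), and the bond between C1 and the first chain carbon is cut to give secondary sulfonate 24 and organomagnesium 28. This is the only stereocentre outside the ladder, and cutting here separates the strained core from a simple chain. The forward step must be a clean SN2 inversion that outruns E2, so the C1 oxygen of 24 must sit on the face of ring D opposite ring A.

**Ether C–O of the chain.** 28 comes from bromide 27, which is cut at the ether oxygen into 25 and 26. Both are commercial; the forward alkylation must stop at mono-substitution of 26.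

**C2–O and the sulfonate O–S bond.** Restoring an oxygen on C2 of 24 (via 23 and 22) leads to diol 21, which is meso. The whole absolute-configuration problem then reduces to telling two enantiotopic hydroxyls apart. The forward demands are high group selectivity from a chiral catalyst and a deoxygenation at C2 that does not disturb the sulfonate or the ladder.

**Acetonide and the C11–C12 hydrogens.** 21 is traced through ketal 20 to alkene 19, which exposes the retron of the contraction. The forward reduction must saturate a strained alkene without cleaving cyclobutane bonds.

**C11=C12 (key).** The alkene of 19 is opened and SO2 is inserted between C11 and C12, with chloride on one side, to give 17. The bond carries no stereocentre and ring C, the most strained element, is replaced by an unstrained five-membered sulfone. The forward step needs deprotonation on the side away from chloride and closure faster than elimination.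

**C11–S and C12–S.** 17 is traced through 15 and 13 to anhydride 12. The two one-carbon arms then come from a cis-anhydride, which guarantees the cis relationship that thiolane closure requires.

**C7–C9 and C8–C10.** A retro-[2+2] of ring B splits 12 into cyclobutene 10 and 11. Four stereocentres are set in one step; the forward cycloaddition must occur on the exo face of 10 with the anhydride turned away from ring A.

**C7=C8.** 10 is opened by the same sulfone retron to 8, and then through 6 and 4 to diester 3. The cis ring fusion is inherited from the cis-diester, no cis-diol of a four-membered ring is needed, and the key reaction is rehearsed on a less strained ring.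

**C1–O and C2–O.** 3 goes back through 2 to 1 by removing the cis-diol. The oxygens serve twice, first as a masked ring D alkene and later as the handle for the chain. The forward dihydroxylation must occur on the face opposite the esters, so that the later inversion puts the chain syn to ring A.

## Other disconnections considered

**Alternative 1:** The cut goes through all four rungs of the ladder (C4–C5, C7–C8, C9–C10, C11–C12) and leaves two molecules of (E)-penta-2,4-dienoic acid A1. In the forward key step two molecules of A1, held parallel and head-to-head by a template or a crystal lattice, undergo two successive [2+2] photocycloadditions to give meso diacid A2 (anti-tricyclo[4.2.0.0(2,5)]octane-cis-3,4-dicarboxylic acid).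
- In favour: rings A, B and C, four bonds and six stereocentres arise in one operation from an achiral C5 acid. The anti topology follows from the s-trans diene, and the cis-diacid sits on C4 and C5, where ring D must be attached.
- Against: the reaction depends on preorganisation. In fluid solution E/Z isomerisation and unselective single cycloadditions would be expected to dominate, and attaching and removing a template costs steps. The carboxyl carbons become only C3 and C6, so C1, C2 and the ring D closure must still be added, and C1 still needs desymmetrisation of a meso intermediate.
- Comparison: on structure A2 is clearly the better answer to the ladder, reaching in one step what the chosen plan reaches at 19 after eleven. On ladder stereocontrol the two are equal, both being enforced by geometry. On mechanism the chosen contraction is an ionic reaction in ordinary glassware, whereas dimerisation of A1 is a templated or solid-state photoreaction that is harder to scale. On step economy Alternative 1 is at least the equal of the chosen plan if ring D can be annulated in about five steps; the chosen plan in return has ring D from its first compound.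

**Alternative 2:** The cut is the C7–C8 bond shared by rings A and B. Forward, irradiation of cis-1,2-dihydrophthalic anhydride A3 closes the cyclohexadiene by a disrotatory four-electron electrocyclisation to the bicyclo[2.2.0]hex-5-ene anhydride A4.
- In favour: rings A and B with their cis fusion come from a unimolecular, fully atom-economic isomerisation. The cyclobutene of A4 is the right place to add ring C, and the anhydride carbons are C3 and C6.
- Against: the closure competes with other photoreactions of the diene, the exo or endo position of the anhydride is not strongly biased, and A4 is a strained, thermally labile cyclobutene. Ring C would still have to be built, most plausibly by photoaddition of 11 and the sulfone contraction of the chosen plan. Ring D and C1 remain unsolved as in Alternative 1.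
- Comparison: A4 is one step from A3, whereas the comparable two-ring compound 10 needs six; this is a real advantage of the alternative. However, 10 already contains ring D, and A4 carries it only as two carboxyl carbons. A unimolecular photoreaction is simpler than the bimolecular sensitised one of step 7 (equal or better), but it gives a more fragile product. The steps saved at the front are likely to be spent on ring D, so no clear gain in step count is seen.

**Alternative 3:** The cut is the C5–C7 bond, with C7 reattached to C1, which leads to the chain-bearing bicyclo[2.2.2]octenone A5. Forward, direct irradiation of A5 causes α-cleavage to an acyl/allyl radical pair that recombines at the far allyl terminus (1,3-acyl shift) to give cyclobutanone A6, in which ring A is closed and the chain already sits on C1.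
- In favour: the chain and its position are fixed from the start, so neither a meso desymmetrisation nor a late coupling at a secondary carbon is needed. The absolute configuration could come from an enantioselective Diels–Alder route to A5, and the C7 carbonyl is a handle for the C7=C8 alkene.
- Against: the 1,3-shift is a photoequilibrium that competes with oxa-di-π-methane rearrangement and decarbonylation, and A6 is itself photolabile. C1 becomes a stereocentre only on hydrogenation of the C1=C6 alkene, where hydrogen must arrive on the face of ring D opposite ring A, and that preference is not assured. Rings B and C are not addressed, so steps 7–12 of the chosen plan would still follow, on unsymmetrical material.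
- Comparison: Alternative 3 is the better solution for C1 and could save steps 14–18. The chosen plan is better for the ladder, to which Alternative 3 contributes only ring A. Mechanistically a reversible radical-pair photoreaction stands against an irreversible ionic contraction. The step counts are about equal on paper; the chosen plan is preferred because its one stereo-defining substitution is invertive and therefore predictable.

Key step: step 11

Remark (assumption on the chemistry): the sense of the Cu(OTf)2/bis(oxazoline) sulfonylation is taken by analogy with cis-cyclohexane-1,2-diol and written for the (R,R) ligand; should the other hydroxyl react, the (S,S) ligand is used and nothing else changes.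

Remark (structures): 1 is the cis, meso diester and is written with both stereodescriptors; in 17 and 19 the dioxolane lies on the face of ring D opposite ring A, as the invertive coupling of step 18 requires; the cyclobutanone of alternative 3 has its carbonyl on the ring-fusion carbon next to the alkene and is therefore named as an oct-4-en-7-one.

## Route

Step 1
Reactants: 1 dimethyl cis-cyclohex-4-ene-1,2-dicarboxylate (meso)
Product: 2 dimethyl t-4,t-5-dihydroxycyclohexane-r-1,c-2-dicarboxylate (meso; hydroxyls cis to each other and trans to both esters)
Conditions: K2OsO2(OH)4 (1 mol%), NMO (1.3 equiv), acetone/H2O 4:1, rt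
Reagents that add atoms: N-methylmorpholine N-oxide, C[N+]1([O-])CCOCC1; water, O (oxygen is relayed through the OsO4 formed from the osmate)
Why: Upjohn dihydroxylation; the homoallylic ester that is axial in either half-chair shields its own face, so OsO4 should add to the face opposite both esters and set the two hydroxyls cis to each other and trans to the esters. Any all-cis diol is removed here by crystallisation or chromatography.

Step 2
Reactants: 2 dimethyl t-4,t-5-dihydroxycyclohexane-r-1,c-2-dicarboxylate
Product: 3 acetonide diester (dimethyl t-4,t-5-isopropylidenedioxycyclohexane-r-1,c-2-dicarboxylate; meso)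
Conditions: Me2C(OMe)2, TsOH·H2O (cat.), acetone, rt
Reagents that add atoms: 2,2-dimethoxypropane, COC(C)(C)OC
Why: Acid-catalysed transketalisation of a cis-1,2-diol; the dioxolane masks the future C1/C2 oxygens against hydride, base, sulfide, peracid and light until step 13.

Step 3
Reactants: 3 acetonide diester
Product: 4 acetonide diol ([t-4,t-5-isopropylidenedioxycyclohexane-r-1,c-2-diyl]dimethanol; meso)
Conditions: LiAlH4, THF, 0 °C to rt; aq. NaOH work-up
Reagents that add atoms: none
Why: Ester reduction with LiAlH4; the ketal is inert and no stereocentre is touched.

Step 4
Reactants: 4 acetonide diol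
Product: 6 bicyclic thiolane (cis-5,6-isopropylidenedioxy-cis-octahydro-2-benzothiophene; dioxolane trans to the sulfur ring; meso), via bis(methanesulfonate) 5 (not isolated)
Conditions: MsCl, Et3N, THF, 0 °C; then Na2S·9H2O, DMF, 60 °C
Reagents that add atoms: sodium sulfide, [Na+].[Na+].[S-2]; methanesulfonyl chloride, CS(=O)(=O)Cl (its atoms are held only in intermediate 5)
Why: Double mesylation followed by double SN2 displacement by sulfide, the second being a 5-exo-tet closure, is the standard thiolane synthesis from a 1,4-diol; the cis arrangement of the two arms inherited from 1 allows the ring to close.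

Step 5
Reactants: 6 bicyclic thiolane
Product: 8 bicyclic α-chloro sulfone (1-chloro 2,2-dioxide of 6; racemic; both chloride epimers), via α-chloro sulfide 7 (not isolated)
Conditions: NCS, CH2Cl2, 0 °C; then mCPBA (2.5 equiv), 0 °C to rt
Reagents that add atoms: N-chlorosuccinimide, O=C1CCC(=O)N1Cl; mCPBA, OOC(=O)c1cccc(Cl)c1
Why: Pummerer-type α-chlorination of the sulfide through its chlorosulfonium salt, then peracid oxidation of the labile α-chloro sulfide to the sulfone without isolation. The two α-CH2 groups are enantiotopic, so 8 is a racemic mixture of chloride epimers, which is irrelevant because all isomers give the same alkene.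

Step 6
Reactants: 8 bicyclic α-chloro sulfone
Product: 10 acetonide-protected cis-bicyclo[4.2.0]oct-7-ene-3,4-diol (rings D and A with C7=C8; dioxolane on the face of ring D opposite ring A; meso), via episulfone 9 (not isolated)
Conditions: KOtBu (3 equiv), THF, 0 °C to rt
Reagents that add atoms: none
Why: Ramberg–Bäcklund contraction: α′-deprotonation, 1,3-displacement of chloride to episulfone 9 and loss of SO2 give the cyclobutene. This contraction of ring-fused thiolane chloro sulfones to fused cyclobutenes is an established reaction type, needs no cis-diol on a four-membered ring, and rehearses step 11 on a less strained ring.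

Step 7
Reactants: 10 acetonide-protected cis-bicyclo[4.2.0]oct-7-ene-3,4-diol; 11 maleic anhydride
Product: 12 cis-anti-cis photoadduct (rings D A B; anhydride fused at C9–C10 anti to ring A; meso)
Conditions: hν (λ > 300 nm, Pyrex), PhCOMe (sensitiser), MeCN, 0 °C; 11 in excess
Reagents that add atoms: none
Why: Triplet-sensitised [2+2] photocycloaddition of the anhydride to a strained cyclobutene through a 1,4-biradical. Approach to the exo face of the cyclobutene (the face of the C4/C5 hydrogens; ring D blocks the other) makes rings D and B anti across ring A, and the anhydride ring turns away from ring A, so C7–C10 are set cis-anti-cis in one step. The dioxolane sits at the far end of ring D and should not interfere.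

Step 8
Reactants: 12 cis-anti-cis photoadduct
Product: 13 C9,C10-bis(hydroxymethyl) compound (meso)
Conditions: LiAlH4, THF, 0 °C to reflux; aq. NaOH work-up
Reagents that add atoms: none
Why: LiAlH4 reduces the cyclic anhydride to the diol; the cis relationship of the two arms is fixed by the anhydride ring.

Step 9
Reactants: 13 C9,C10-bis(hydroxymethyl) compound
Product: 15 tetracyclic thiolane (sulfur bridging C11 and C12; meso), via bis(methanesulfonate) 14 (not isolated)
Conditions: MsCl, Et3N, THF, 0 °C; then Na2S·9H2O, DMF, 60 °C
Reagents that add atoms: sodium sulfide, [Na+].[Na+].[S-2]; methanesulfonyl chloride, CS(=O)(=O)Cl (its atoms are held only in intermediate 14)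
Why: The same mesylation and double SN2 displacement by sulfide as in step 4, here closing the 3-thiabicyclo[3.2.0]heptane unit on the cis-disposed arms.

Step 10
Reactants: 15 tetracyclic thiolane
Product: 17 acetonide-protected tetracyclic α-chloro sulfone (C11-chloro S,S-dioxide of 15; racemic; both chloride epimers), via α-chloro sulfide 16 (not isolated)
Conditions: NCS, CH2Cl2, 0 °C; then mCPBA (2.5 equiv), 0 °C to rt
Reagents that add atoms: N-chlorosuccinimide, O=C1CCC(=O)N1Cl; mCPBA, OOC(=O)c1cccc(Cl)c1
Why: α-Chlorination of the sulfide and oxidation to the sulfone as in step 5; the ketal and the saturated rings are inert to both reagents, and the mixture of isomers is used as such.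

Step 11
Reactants: 17 acetonide-protected tetracyclic α-chloro sulfone
Product: 19 acetonide-protected anti-[3]-ladderene (C11=C12; meso), via episulfone 18 (not isolated)
Conditions: KOtBu (3 equiv), THF, −20 °C to rt
Reagents that add atoms: none
Why: Ramberg–Bäcklund contraction: tert-butoxide removes a proton from the CH2 carbon on the far side of sulfur (C12), the carbanion displaces chloride at C11 in an intramolecular 1,3-substitution that forms the C11–C12 bond in episulfone 18, and 18 loses SO2 by cheletropic extrusion to leave the C11=C12 alkene of ring C. The closest known reaction type is the contraction of 3-thiabicyclo[3.2.0]heptane α-chloro sulfones to bicyclo[2.2.0]hex-2-enes, the substructure of rings B and C here, and step 6 runs the same reaction on a less strained ring. Ring C is closed as the carbocyclic part of the bicyclic episulfone: the carbanion closes the thiirane dioxide in a 3-exo-tet mode, and the four-membered carbocycle is what remains once sulfur is expelled. No stereocentre is created, since C11 and C12 become sp2 and an alkene in a four-membered ring can only be cis; for the same reason both chloride epimers and both mirror-image placements of chlorine in 17 converge on one product. The selectivity needed is deprotonation at C12 followed by closure, in preference to β-elimination of HCl towards C9; it is secured because only the hydrogens next to the sulfone are acidified, those on C9 and C10 are not, and deprotonation at the chlorine-bearing carbon is reversible and unproductive. The ring-fusion carbons C4–C10 are never part of a reacting centre, so the cis-anti-cis ladder set in step 7 is carried through unchanged. The strain of the third cyclobutane is paid for by irreversible loss of chloride and SO2, and the temperature is kept low so that the strained alkene is not exposed to warm alkoxide.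

Step 12
Reactants: 19 acetonide-protected anti-[3]-ladderene
Product: 20 acetonide-protected anti-[3]-ladderane-1,2-diol (meso)
Conditions: 2-nitrobenzenesulfonohydrazide, Et3N, CH2Cl2, rt
Reagents that add atoms: none
Why: Diimide generated from the sulfonohydrazide transfers two hydrogens to the strained cis alkene in a concerted syn addition. It is chosen over catalytic hydrogenation because no metal surface that could cleave strained C–C bonds is present, and the ketal survives the near-neutral medium.

Step 13
Reactants: 20 acetonide-protected anti-[3]-ladderane-1,2-diol
Product: 21 meso anti-[3]-ladderane-1,2-diol (both hydroxyls on the face of ring D opposite ring A; C1 S and C2 R)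
Conditions: 1 M HCl, THF, rt
Reagents that add atoms: none
Why: Aqueous acid hydrolysis of the acetonide; the saturated ladder has no acid-labile site under these mild conditions.

Step 14
Reactants: 21 meso anti-[3]-ladderane-1,2-diol
Product: 22 C1 mono(4-methylbenzenesulfonate) of 21 (C1 S; single enantiomer)
Conditions: Cu(OTf)2 (10 mol%), (R,R)-Ph-box [2,2′-isopropylidenebis((4R)-4-phenyl-2-oxazoline)] (10 mol%), TsCl (1.2 equiv), K2CO3, CH2Cl2, 0 °C to rt
Reagents that add atoms: 4-methylbenzenesulfonyl chloride, Cc1ccc(cc1)S(=O)(=O)Cl
Why: Enantioselective monosulfonylation of a meso cis-1,2-diol: the diol chelates divalent copper held in the C2-symmetric bis(oxazoline), which activates it so that carbonate-assisted sulfonylation occurs at one enantiotopic oxygen only. The ligand enantiomer is chosen so that the C1 oxygen reacts, which fixes the absolute configuration of the whole molecule, and the monosulfonate is a poorer chelator, so double sulfonylation is slow. The sulfonate is used rather than an ester because it is the leaving group of step 18 and cannot migrate to the neighbouring oxygen.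

Step 15
Reactants: 22 C1 mono(4-methylbenzenesulfonate) of 21
Product: 23 C2 O-phenyl thionocarbonate of 22
Conditions: PhOC(S)Cl, pyridine, DMAP (cat.), CH2Cl2, rt
Reagents that add atoms: O-phenyl chlorothionoformate, ClC(=S)Oc1ccccc1
Why: Acylation of the remaining secondary alcohol under mild conditions gives the Barton–McCombie precursor; no strong base is used, so the neighbouring sulfonate is not disturbed.

Step 16
Reactants: 23 C2 O-phenyl thionocarbonate of 22
Product: 24 anti-[3]-ladderan-1-yl 4-methylbenzenesulfonate (C1 R; sulfonate on the face of ring D opposite ring A)
Conditions: Bu3SnH (3 equiv, 0.3 M), AIBN, toluene, 85 °C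
Reagents that add atoms: none
Why: Barton–McCombie deoxygenation: the stannyl radical adds to C=S, the C2–O bond fragments, and the secondary C2 radical abstracts hydrogen from Bu3SnH. C2 is separated from ring A by C3, so no cyclobutylcarbinyl ring opening is possible, and alkyl sulfonates are inert to stannyl radicals; a high stannane concentration keeps hydrogen transfer fast.

Step 17
Reactants: 25 cis-2-phenyl-1,3-dioxan-5-ol; 26 1,8-dibromooctane
Product: 27 cis-5-(8-bromooctyloxy)-2-phenyl-1,3-dioxane
Conditions: NaH, DMF, 0 °C; then 26 (4 equiv), rt
Reagents that add atoms: none
Why: Williamson etherification of the sodium alkoxide with a primary bromide; the excess of dibromide suppresses double alkylation and is recovered.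

Step 18
Reactants: 24 anti-[3]-ladderan-1-yl 4-methylbenzenesulfonate; 27 cis-5-(8-bromooctyloxy)-2-phenyl-1,3-dioxane
Product: 29 cis-5-[8-(anti-[3]-ladderan-1-yl)octyloxy]-2-phenyl-1,3-dioxane (C1 S; chain syn to ring A), via Grignard reagent 28 (not isolated)
Conditions: Mg, THF, 40 °C; then 24, CuI (10 mol%), TMEDA (20 mol%), LiOMe (1 equiv), THF, 0 °C
Reagents that add atoms: magnesium, [Mg] (held only in intermediate 28; nothing beyond the two reactants stays in 29)
Why: Copper-catalysed cross-coupling of a primary alkyl Grignard reagent with an unactivated secondary tosylate, which proceeds by SN2 attack of an alkylcuprate with inversion: the nucleophile enters C1 from the face syn to ring A while the sulfonate leaves from the opposite face, which sets the last stereocentre. TMEDA and LiOMe are the additives that favour substitution over elimination in this reaction type, and the acetal and ether are inert to the organometallic.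

Step 19
Reactants: 29 cis-5-[8-(anti-[3]-ladderan-1-yl)octyloxy]-2-phenyl-1,3-dioxane
Product: 30 2-[8-(anti-[3]-ladderan-1-yl)octyloxy]propane-1,3-diol (target CNP0193334.1)
Conditions: AcOH/H2O 4:1, 45 °C
Reagents that add atoms: none
Why: Acid hydrolysis of the benzylidene acetal frees the 1,3-diol; the dialkyl ether and the saturated ladder are stable to warm aqueous acetic acid.

## Compound list

1 | dimethyl cis-cyclohex-4-ene-1,2-dicarboxylate (meso) | COC(=O)[C@@H]1CC=CC[C@@H]1C(=O)OC | starting material
2 | dimethyl t-4,t-5-dihydroxycyclohexane-r-1,c-2-dicarboxylate (meso) | O[C@@H]1[C@H](O)C[C@@H](C(=O)OC)[C@H](C1)C(=O)OC | intermediate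
3 | acetonide diester (meso) | CC1(C)O[C@@H]2[C@H](O1)C[C@@H](C(=O)OC)[C@H](C2)C(=O)OC | intermediate
4 | acetonide diol (meso) | CC1(C)O[C@@H]2[C@H](O1)C[C@@H](CO)[C@H](C2)CO | intermediate
5 | bis(methanesulfonate) of 4 | CC1(C)O[C@@H]2[C@H](O1)C[C@@H](COS(C)(=O)=O)[C@H](C2)COS(C)(=O)=O | intermediate
6 | bicyclic thiolane (meso) | CC1(C)O[C@@H]2[C@H](O1)C[C@@H]3[C@H](C2)CSC3 | intermediate
7 | 1-chloro derivative of 6 (racemic; both chloride epimers) | CC1(C)O[C@@H]2[C@H](O1)C[C@@H]3[C@H](C2)C(Cl)SC3 | intermediate
8 | bicyclic α-chloro sulfone (racemic; both chloride epimers) | CC1(C)O[C@@H]2[C@H](O1)C[C@@H]3[C@H](C2)C(Cl)S(=O)(=O)C3 | intermediate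
9 | episulfone from 8 (sulfur exo) | CC1(C)O[C@@H]2[C@H](O1)C[C@@H]3[C@H](C2)[C@H]4S(=O)(=O)[C@@H]34 | intermediate
10 | acetonide-protected cis-bicyclo[4.2.0]oct-7-ene-3,4-diol (meso) | CC1(C)O[C@@H]2[C@H](O1)C[C@@H]3[C@H](C2)C=C3 | intermediate
11 | maleic anhydride | O=C1OC(=O)C=C1 | starting material
12 | cis-anti-cis photoadduct anhydride (meso) | CC1(C)O[C@@H]2[C@H](O1)C[C@@H]4[C@H](C2)[C@H]5[C@@H]6C(=O)OC(=O)[C@@H]6[C@@H]45 | intermediate
13 | C9,C10-bis(hydroxymethyl) compound (meso) | CC1(C)O[C@@H]2[C@H](O1)C[C@@H]4[C@H](C2)[C@H]5[C@H](CO)[C@H](CO)[C@@H]45 | intermediate
14 | bis(methanesulfonate) of 13 | CC1(C)O[C@@H]2[C@H](O1)C[C@@H]4[C@H](C2)[C@H]5[C@H](COS(C)(=O)=O)[C@H](COS(C)(=O)=O)[C@@H]45 | intermediate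
15 | tetracyclic thiolane (meso) | CC1(C)O[C@@H]2[C@H](O1)C[C@@H]4[C@H](C2)[C@H]5[C@@H]6CSC[C@@H]6[C@@H]45 | intermediate
16 | C11-chloro derivative of 15 (racemic; both chloride epimers) | CC1(C)O[C@@H]2[C@H](O1)C[C@@H]4[C@H](C2)[C@H]5[C@@H]6C(Cl)SC[C@@H]6[C@@H]45 | intermediate
17 | acetonide-protected tetracyclic α-chloro sulfone (racemic; both chloride epimers) | CC1(C)O[C@@H]2[C@H](O1)C[C@@H]4[C@H](C2)[C@H]5[C@@H]6C(Cl)S(=O)(=O)C[C@@H]6[C@@H]45 | intermediate
18 | episulfone from 17 (sulfur anti to ring B) | CC1(C)O[C@@H]2[C@H](O1)C[C@@H]4[C@H](C2)[C@H]5[C@@H]6[C@H]7S(=O)(=O)[C@H]7[C@@H]6[C@@H]45 | intermediate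
19 | acetonide-protected anti-[3]-ladderene (meso) | CC1(C)O[C@@H]2[C@H](O1)C[C@@H]4[C@H](C2)[C@H]5[C@@H]6C=C[C@@H]6[C@@H]45 | intermediate
20 | acetonide-protected anti-[3]-ladderane-1,2-diol (meso) | CC1(C)O[C@@H]2[C@H](O1)C[C@@H]4[C@H](C2)[C@H]5[C@@H]6CC[C@@H]6[C@@H]45 | intermediate
21 | meso anti-[3]-ladderane-1,2-diol | O[C@@H]1[C@H](O)C[C@@H]2[C@H](C1)[C@H]1[C@@H]3CC[C@@H]3[C@@H]21 | intermediate
22 | C1 mono(4-methylbenzenesulfonate) of 21 | Cc1ccc(cc1)S(=O)(=O)O[C@@H]1[C@H](O)C[C@@H]2[C@H](C1)[C@H]1[C@@H]3CC[C@@H]3[C@@H]21 | intermediate
23 | C2 O-phenyl thionocarbonate of 22 | Cc1ccc(cc1)S(=O)(=O)O[C@@H]1[C@H](OC(=S)Oc2ccccc2)C[C@@H]2[C@H](C1)[C@H]1[C@@H]3CC[C@@H]3[C@@H]21 | intermediate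
24 | anti-[3]-ladderan-1-yl 4-methylbenzenesulfonate | Cc1ccc(cc1)S(=O)(=O)O[C@@H]1CC[C@@H]2[C@H](C1)[C@H]1[C@@H]3CC[C@@H]3[C@@H]21 | intermediate
25 | cis-2-phenyl-1,3-dioxan-5-ol | O[C@H]1CO[C@@H](c2ccccc2)OC1 | starting material
26 | 1,8-dibromooctane | BrCCCCCCCCBr | starting material
27 | cis-5-(8-bromooctyloxy)-2-phenyl-1,3-dioxane | BrCCCCCCCCO[C@H]1CO[C@@H](c2ccccc2)OC1 | intermediate
28 | Grignard reagent from 27 | Br[Mg]CCCCCCCCO[C@H]1CO[C@@H](c2ccccc2)OC1 | intermediate
29 | cis-5-[8-(anti-[3]-ladderan-1-yl)octyloxy]-2-phenyl-1,3-dioxane | O(CCCCCCCC[C@H]1CC[C@@H]2[C@H](C1)[C@H]1[C@@H]3CC[C@@H]3[C@@H]21)[C@H]1CO[C@@H](c2ccccc2)OC1 | intermediate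
30 | 2-[8-(anti-[3]-ladderan-1-yl)octyloxy]propane-1,3-diol | OCC(CO)OCCCCCCCC[C@H]1CC[C@@H]2[C@H](C1)[C@H]1[C@@H]3CC[C@@H]3[C@@H]21 | target

## Step count and least certain steps

Total step count: 19. Longest linear sequence: 18 (steps 1–16, 18 and 19); step 17 is a one-step side branch.

**Step 11 (key step).** The most likely failure is slow closure of the strained bicyclic episulfone, so that base-induced 1,2-elimination of HCl or attack of alkoxide on the newly formed strained alkene takes over; the third cyclobutane adds strain to the closure that step 6 did not have to bear. The fallback contracts a carbocycle with loss of N2 instead of a heterocycle with loss of SO2. It sets out from 10: photocycloaddition with cyclopent-2-enone should give the cis-anti-cis cyclopentanone F1. Formylation (NaH, HCO2Et) to the hydroxymethylene ketone F2 and deformylative diazo transfer (4-acetamidobenzenesulfonyl azide, Et3N) give the α-diazo ketone F3. Photochemical Wolff rearrangement in aqueous THF contracts the five-membered ring to the cyclobutanecarboxylic acid F4, with the carboxyl on C11. Coupling with 1-hydroxypyridine-2(1H)-thione (DCC) gives the thiohydroxamate ester F5, and Barton decarboxylation (t-BuSH, visible light) removes the carboxyl. The route is rejoined at 20; the detour bypasses steps 7–10 and 12 as well.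

**Step 7.** The most likely failure is inefficient cross-cycloaddition: self-dimerisation of excited 11 and Paternò–Büchi addition of the ketone sensitiser to the strained alkene consume the partners, or exo/anti selectivity is eroded during biradical closure. The fallback uses a different chromophore that needs no aromatic ketone and gives a shorter way to the diol. It sets out from 10: irradiation with furan-2(5H)-one in acetone should give the cyclobutane-fused γ-lactone F6, which LiAlH4 reduces directly to 13, where the route is rejoined.

**Step 14.** The most likely failure is insufficient discrimination between the two enantiotopic hydroxyls, because the ladder makes the two faces of the copper chelate unequal in a way the simple cyclic models are not, or bis-sulfonylation. The fallback replaces metal-catalysed group selection by an enzymatic one. It sets out from 21: lipase-catalysed transesterification with vinyl acetate (Burkholderia cepacia lipase, t-BuOMe, rt) should acylate one hydroxyl selectively, and the lipase is selected for the sense that puts the acetate on C2 (F7). Immediate tosylation of the free C1 hydroxyl (TsCl, pyridine) gives F8 and forestalls acetyl migration, which would racemise F7. Mild methanolysis (K2CO3, MeOH, 0 °C) removes the acetate and rejoins the route at 22.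

**Step 18.** The most likely failure is E2 elimination: the secondary sulfonate can become axial with anti-periplanar hydrogens on C2 and C6, and elimination by the basic organometallic then outruns substitution. The fallback is a radical cross-coupling instead of an SN2 reaction. It sets out from 24: NaI in acetone gives the iodide F9, whose configuration is immaterial, and the organozinc bromide F10 is made from 27 with Zn dust in DMA. Negishi coupling with Ni(cod)2 (zerovalent nickel) and 2,6-bis[(4S)-4-sec-butyl-2-oxazolin-2-yl]pyridine joins them through the C1 radical, which cannot open ring A because C6 lies between. Bond formation on the more open face of ring D, the one syn to ring A, should favour 29, where the route is rejoined; a C1 epimer, if formed, would have to be separated.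

## Further compounds

F1 | step 11 | cis-anti-cis cyclopentanone photoadduct of 10 (racemic; carbonyl carbon bonded to C9) | CC1(C)O[C@@H]2[C@H](O1)C[C@@H]4[C@H](C2)[C@H]5[C@@H]6C(=O)CC[C@@H]6[C@@H]45
F2 | step 11 | α-hydroxymethylene ketone from F1 | CC1(C)O[C@@H]2[C@H](O1)C[C@@H]4[C@H](C2)[C@H]5[C@@H]6C(=O)C(=CO)C[C@@H]6[C@@H]45
F3 | step 11 | α-diazo ketone from F2 | CC1(C)O[C@@H]2[C@H](O1)C[C@@H]4[C@H](C2)[C@H]5[C@@H]6C(=O)C(=[N+]=[N-])C[C@@H]6[C@@H]45
F4 | step 11 | acetonide-protected anti-[3]-ladderane-1,2-diol-11-carboxylic acid (both C11 epimers) | CC1(C)O[C@@H]2[C@H](O1)C[C@@H]4[C@H](C2)[C@H]5[C@@H]6C(C(=O)O)C[C@@H]6[C@@H]45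
F5 | step 11 | thiohydroxamate (Barton) ester of F4 | CC1(C)O[C@@H]2[C@H](O1)C[C@@H]4[C@H](C2)[C@H]5[C@@H]6C(C(=O)ON7C=CC=CC7=S)C[C@@H]6[C@@H]45
F6 | step 7 | cis-anti-cis γ-lactone photoadduct of 10 with furan-2(5H)-one (racemic) | CC1(C)O[C@@H]2[C@H](O1)C[C@@H]4[C@H](C2)[C@H]5[C@@H]6C(=O)OC[C@@H]6[C@@H]45
F7 | step 14 | C2 monoacetate of 21 | O[C@@H]1[C@H](OC(C)=O)C[C@@H]2[C@H](C1)[C@H]1[C@@H]3CC[C@@H]3[C@@H]21
F8 | step 14 | C2 acetate of 22 | Cc1ccc(cc1)S(=O)(=O)O[C@@H]1[C@H](OC(C)=O)C[C@@H]2[C@H](C1)[C@H]1[C@@H]3CC[C@@H]3[C@@H]21
F9 | step 18 | anti-[3]-ladderan-1-yl iodide (iodine syn to ring A) | I[C@H]1CC[C@@H]2[C@H](C1)[C@H]1[C@@H]3CC[C@@H]3[C@@H]21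
F10 | step 18 | alkylzinc bromide from 27 | Br[Zn]CCCCCCCCO[C@H]1CO[C@@H](c2ccccc2)OC1
A1 | alternative 1 | (E)-penta-2,4-dienoic acid | OC(=O)/C=C/C=C
A2 | alternative 1 | anti-tricyclo[4.2.0.0(2,5)]octane-cis-3,4-dicarboxylic acid (meso) | OC(=O)[C@@H]2[C@H](C(O)=O)[C@H]1[C@@H]3CC[C@@H]3[C@@H]21
A3 | alternative 2 | cis-1,2-dihydrophthalic anhydride | O=C1OC(=O)[C@@H]2C=CC=C[C@H]12
A4 | alternative 2 | exo-bicyclo[2.2.0]hex-5-ene-2,3-dicarboxylic anhydride | O=C1[C@@H]2[C@H](C(=O)O1)[C@H]1C=C[C@@H]21
A5 | alternative 3 | 1-[8-(tert-butyldimethylsilyloxy)octyl]bicyclo[2.2.2]oct-5-en-2-one | O=C1C[C@@H]2CC[C@@]1(CCCCCCCCO[Si](C)(C)C(C)(C)C)C=C2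
A6 | alternative 3 | 4-[8-(tert-butyldimethylsilyloxy)octyl]-cis-bicyclo[4.2.0]oct-4-en-7-one | CC(C)(C)[Si](C)(C)OCCCCCCCCC=1CC[C@@H]2[C@H](C=1)C(=O)C2
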